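## Retrosynthetic overview

- (5'S)-4,5'-retro-β,β-carotene ⇒ its 14'-cis isomer ⇒ the 14',15'-didehydro compound ⇒ a C15 carbinol. The retro system of the ring A half (C4=C5, C6=C7 … C14=C15) comes from a 1,12-dehydration (OH from C15, H from C4). The C15–C15' bond comes from adding a ring B C20 acetylide to C15 of all-trans-retinal.
- The C20 enyne (C6'=C7' … C14'≡C15') is grown from the ring B ketone: ethynyl addition and Meyer–Schuster rearrangement (C7', C8'), Wittig (C9', C10'), Horner–Wadsworth–Emmons and reduction (C11', C12'), Wittig (C13', C14'), Colvin alkynylation (C15').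
- The strategy rests on the only stereocentre, C5' (H, CH3) of the saturated ring B (C1'–C6'), next to the exocyclic C6'=C7' bond. It is the α-carbon of 2,2,6-trimethylcyclohexanone and is set by ene-reductase reduction of the C2=C3 bond of 2,6,6-trimethylcyclohex-2-enone. The enone is made by dehydrogenating the racemic ketone, so the sequence is a deracemisation.
- No ring is formed: ring B is bought as the racemic ketone and ring A arrives with retinal.

Key step: step 3

Assumption: carotenoid numbering is used (ring A = C1–C6 with C4=C5; ring B = C1'–C6' with C5'). The carbinol carbons made in steps 4 and 11 are transient stereocentres that become sp2 later; 5 is drawn as the expected major epimer and 14 as the C15 epimer mixture.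

## Route

Step 1
Reactants: 1 (±)-2,2,6-trimethylcyclohexan-1-one
Product: 2 trimethyl[(2,6,6-trimethylcyclohex-1-en-1-yl)oxy]silane
Conditions: Me3SiOTf, Et3N, CH2Cl2, 0 °C → rt
Reagents that add atoms: trimethylsilyl trifluoromethanesulfonate, C[Si](C)(C)OS(=O)(=O)C(F)(F)F
Why: Soft enolisation and O-silylation can only occur toward C6, the sole carbon with an α-hydrogen, so a single tetrasubstituted silyl enol ether should form and the stereocentre of the racemate is erased on purpose.

Step 2
Reactants: 2 trimethyl[(2,6,6-trimethylcyclohex-1-en-1-yl)oxy]silane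
Product: 3 2,6,6-trimethylcyclohex-2-en-1-one
Conditions: Pd(OAc)2 (10 mol%), O2 (1 atm), DMSO, rt
Reagents that add atoms: none
Why: Saegusa–Ito oxidation, in which divalent palladium forms the α-palladated ketone at the methyl-bearing carbon and β-hydride elimination into the ring gives the conjugated enone while O2 reoxidises zerovalent palladium.

Step 3
Reactants: 3 2,6,6-trimethylcyclohex-2-en-1-one
Product: 4 (S)-2,2,6-trimethylcyclohexan-1-one
Conditions: S-selective ene-reductase (FMN-dependent, Old Yellow Enzyme family, chosen by screening), NADP+ (cat.), D-glucose, glucose dehydrogenase, KH2PO4/K2HPO4 buffer pH 7.0, 5% DMSO, 30 °C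
Reagents that add atoms: none
Why: The enzyme-bound reduced flavin, recharged by NADPH, transfers hydride from N5 to C3 of the enone (the β-carbon, later C4') while the carbonyl is polarised by two hydrogen-bond donors, and an active-site tyrosine then protonates C2 (later C5') from the opposite face, a net trans-hydrogenation of the C=C bond. The closest known reaction type is the Old Yellow Enzyme reduction of 2-alkylcyclohex-2-enones such as 2-methylcyclohexenone and ketoisophorone, so the reaction class is established and only the enantiomer delivered for this substrate remains to be secured. No ring is closed; ring B is carried through unchanged. The single new stereocentre, C2 of the ketone (C5' of the target, H and CH3), is controlled by the catalyst: the face of Cα protonation is fixed by the orientation in which the enone lies over the flavin, so a homologue or pocket variant that binds it in the orientation leading to S (possibly the flipped one relative to simple 2-methylcyclohexenone) is selected by screening and, if needed, mutation of the residues lining the substrate pocket. The step needs enantioselectivity, chemoselectivity for C=C over C=O and freedom from racemisation: the gem-dimethyl carbon leaves one enone and one enolisable position, ene-reductases do not reduce the carbonyl, and at pH 7 the hindered tertiary α-hydrogen of the product should not exchange. Because the enone comes from the racemic ketone, all material is funnelled into one enantiomer.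

Step 4
Reactants: 4 (S)-2,2,6-trimethylcyclohexan-1-one
Product: 5 (1R,6S)-1-ethynyl-2,2,6-trimethylcyclohexan-1-ol
Conditions: HC≡CMgBr, anhydrous CeCl3, THF, −78 → 0 °C; H2O
Reagents that add atoms: ethynylmagnesium bromide, C#C[Mg]Br
Why: The organocerium acetylide is strongly nucleophilic but barely basic, so it should add to the hindered carbonyl (mainly axially, away from the axial C2 methyl) without enolising C6, and the configuration of the new carbinol carbon is immaterial because it is planarised in step 5.

Step 5
Reactants: 5 (1R,6S)-1-ethynyl-2,2,6-trimethylcyclohexan-1-ol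
Product: 6 (2E)-2-[(6S)-2,2,6-trimethylcyclohexylidene]acetaldehyde
Conditions: MoO2(acac)2, Ph3PAuCl, AgOTf (each 1–2 mol%), toluene, rt
Reagents that add atoms: none
Why: Meyer–Schuster rearrangement in which the oxo-molybdenum ester of the tertiary alcohol shifts oxygen 1,3 onto the gold-activated alkyne without a free carbocation, which avoids the Rupe pathway and γ-enolisation at C5', and the enal is expected to settle as the E isomer (formyl-bearing carbon syn to the CH(CH3) carbon and away from the quaternary carbon), any Z isomer being re-equilibrated with a trace of I2.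

Step 6
Reactants: 6 (2E)-2-[(6S)-2,2,6-trimethylcyclohexylidene]acetaldehyde
Product: 7 (2E,4E)-2-methyl-4-[(6S)-2,2,6-trimethylcyclohexylidene]but-2-enal
Conditions: Ph3P=C(CH3)CHO, toluene, 80 °C
Reagents that add atoms: 2-(triphenylphosphoranylidene)propanal, CC(C=O)=P(c1ccccc1)(c1ccccc1)c1ccccc1
Why: Wittig olefination with a formyl-stabilised ylide should give the α-methyl enal directly and E-selectively under salt-free, non-basic conditions, so C5' is not exposed to base and the more hindered, less electrophilic product does not react a second time.

Step 7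
Reactants: 7 (2E,4E)-2-methyl-4-[(6S)-2,2,6-trimethylcyclohexylidene]but-2-enal
Product: 8 (2E,4E,6E)-N-methoxy-N,4-dimethyl-6-[(6S)-2,2,6-trimethylcyclohexylidene]hexa-2,4-dienamide
Conditions: (EtO)2P(O)CH2C(O)N(OMe)Me, NaH, THF, 0 °C → rt
Reagents that add atoms: diethyl {2-[methoxy(methyl)amino]-2-oxoethyl}phosphonate, CCOP(=O)(CC(=O)N(C)OC)OCC
Why: Horner–Wadsworth–Emmons olefination of the aldehyde with the stabilised sodium phosphonate is reliably E-selective and installs a Weinreb amide from which the aldehyde oxidation level is reached in one further step.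

Step 8
Reactants: 8 (2E,4E,6E)-N-methoxy-N,4-dimethyl-6-[(6S)-2,2,6-trimethylcyclohexylidene]hexa-2,4-dienamide
Product: 9 (2E,4E,6E)-4-methyl-6-[(6S)-2,2,6-trimethylcyclohexylidene]hexa-2,4-dienal
Conditions: i-Bu2AlH, THF, −78 °C; aq. potassium sodium tartrate (KNaC4H4O6)
Reagents that add atoms: none
Why: Hydride adds once to the Weinreb amide to give a chelated tetrahedral aluminate that collapses to the aldehyde only on work-up, so the trienal should be obtained without over-reduction or conjugate reduction.

Step 9
Reactants: 9 (2E,4E,6E)-4-methyl-6-[(6S)-2,2,6-trimethylcyclohexylidene]hexa-2,4-dienal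
Product: 10 (2E,4E,6E,8E)-2,6-dimethyl-8-[(6S)-2,2,6-trimethylcyclohexylidene]octa-2,4,6-trienal
Conditions: Ph3P=C(CH3)CHO, toluene, 80 °C
Reagents that add atoms: 2-(triphenylphosphoranylidene)propanal, CC(C=O)=P(c1ccccc1)(c1ccccc1)c1ccccc1
Why: The same E-selective Wittig olefination with the formyl-stabilised ylide adds C13' with its methyl group and C14' as the aldehyde in one neutral step.

Step 10
Reactants: 10 (2E,4E,6E,8E)-2,6-dimethyl-8-[(6S)-2,2,6-trimethylcyclohexylidene]octa-2,4,6-trienal
Product: 11 (1E,6S)-1-[(2E,4E,6E)-3,7-dimethylnona-2,4,6-trien-8-yn-1-ylidene]-2,2,6-trimethylcyclohexane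
Conditions: Me3SiCHN2, n-BuLi, THF, −78 °C → rt
Reagents that add atoms: (trimethylsilyl)diazomethane, C[Si](C)(C)C=[N+]=[N-]
Why: Colvin rearrangement, in which lithiated trimethylsilyldiazomethane adds to the aldehyde, Peterson-type loss of silanolate and then of N2 gives an alkylidene carbene, and its 1,2-hydrogen shift yields the terminal alkyne, under methanol-free conditions that avoid the conjugate addition enals suffer in carbonate/methanol alkynylations.

Step 11
Reactants: 11 (1E,6S)-1-[(2E,4E,6E)-3,7-dimethylnona-2,4,6-trien-8-yn-1-ylidene]-2,2,6-trimethylcyclohexane; 12 all-trans-retinal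
Product: 14 C40 ynol: retinal skeleton (ring A, 7E,9E,11E,13E) carrying OH at C15 and bonded there to the alkyne carbon C15' of the ring B enyne (C15 epimers, 5'S), via lithium acetylide 13 (not isolated)
Conditions: n-BuLi, THF, −78 °C; then 12, −78 → −20 °C; H2O
Reagents that add atoms: none
Why: 1,2-Addition of a lithium acetylide to the aldehyde of retinal forms the C15–C15' bond, and the unselective new carbinol centre C15 is of no consequence because it becomes sp2 in step 12.

Step 12
Reactants: 14 C40 ynol
Product: 15 (5'S,6E,6'E)-14',15'-didehydro-4,5'-retro-β,β-carotene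
Conditions: p-TsOH·H2O (cat.), 4 Å molecular sieves, toluene, 0 °C → rt; Et3N
Reagents that add atoms: none
Why: Acid-catalysed vinylogous (1,12) dehydration of the retinol-to-anhydroretinol type, in which ionisation at C15 gives a cation delocalised from C13 to C5 and loss of a C4 proton moves every double bond of the ring A half into the retro position, while proton loss at C5' is disfavoured because across the triple bond it would create a cumulene, so the stereocentre should survive.

Step 13
Reactants: 15 (5'S,6E,6'E)-14',15'-didehydro-4,5'-retro-β,β-carotene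
Product: 16 (5'S,6E,14'Z,6'E)-4,5'-retro-β,β-carotene
Conditions: H2 (1 atm, 1 equiv), Pd/CaCO3 poisoned with Pb(OAc)2 (Lindlar catalyst), quinoline, toluene, rt
Reagents that add atoms: none
Why: Semi-hydrogenation over lead-poisoned palladium with quinoline should stop at the cis-alkene and leave the conjugated double bonds untouched, as in the classical polyenyne-to-carotene reductions, because the alkyne is adsorbed far more strongly than the alkenes.

Step 14
Reactants: 16 (5'S,6E,14'Z,6'E)-4,5'-retro-β,β-carotene
Product: 17 (5'S,6E,6'E)-all-trans-4,5'-retro-β,β-carotene (CNP0257724.1)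
Conditions: I2 (cat.), toluene, diffuse daylight, rt; crystallisation
Reagents that add atoms: none
Why: Iodine-catalysed stereomutation by reversible addition of iodine atoms should relax the hindered 14'-cis bond, which clashes with the C13' methyl group, and any minor 6- or 6'-isomers to the thermodynamically preferred all-trans polyene without involving the sp3 centre C5'.

## Compound list

1 | (±)-2,2,6-trimethylcyclohexan-1-one | CC1CCCC(C)(C)C1=O | starting material
2 | trimethyl[(2,6,6-trimethylcyclohex-1-en-1-yl)oxy]silane | CC1=C(O[Si](C)(C)C)C(C)(C)CCC1 | intermediate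
3 | 2,6,6-trimethylcyclohex-2-en-1-one | CC1=CCCC(C)(C)C1=O | intermediate
4 | (S)-2,2,6-trimethylcyclohexan-1-one | O=C1[C@@H](C)CCCC1(C)C | intermediate
5 | (1R,6S)-1-ethynyl-2,2,6-trimethylcyclohexan-1-ol (expected major carbinol epimer) | C#C[C@@]1(O)[C@@H](C)CCCC1(C)C | intermediate
6 | (2E)-2-[(6S)-2,2,6-trimethylcyclohexylidene]acetaldehyde | O=C/C=C1\[C@@H](C)CCCC1(C)C | intermediate
7 | (2E,4E)-2-methyl-4-[(6S)-2,2,6-trimethylcyclohexylidene]but-2-enal | O=C/C(C)=C/C=C1\[C@@H](C)CCCC1(C)C | intermediate
8 | (2E,4E,6E)-N-methoxy-N,4-dimethyl-6-[(6S)-2,2,6-trimethylcyclohexylidene]hexa-2,4-dienamide | CON(C)C(=O)/C=C/C(C)=C/C=C1\[C@@H](C)CCCC1(C)C | intermediate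
9 | (2E,4E,6E)-4-methyl-6-[(6S)-2,2,6-trimethylcyclohexylidene]hexa-2,4-dienal | O=C/C=C/C(C)=C/C=C1\[C@@H](C)CCCC1(C)C | intermediate
10 | (2E,4E,6E,8E)-2,6-dimethyl-8-[(6S)-2,2,6-trimethylcyclohexylidene]octa-2,4,6-trienal | O=C/C(C)=C/C=C/C(C)=C/C=C1\[C@@H](C)CCCC1(C)C | intermediate
11 | (1E,6S)-1-[(2E,4E,6E)-3,7-dimethylnona-2,4,6-trien-8-yn-1-ylidene]-2,2,6-trimethylcyclohexane | C#C/C(C)=C/C=C/C(C)=C/C=C1\[C@@H](C)CCCC1(C)C | intermediate
12 | all-trans-retinal | CC1=C(/C=C/C(C)=C/C=C/C(C)=C/C=O)C(C)(C)CCC1 | starting material
13 | lithium acetylide of 11 | [Li]C#C/C(C)=C/C=C/C(C)=C/C=C1\[C@@H](C)CCCC1(C)C | intermediate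
14 | C40 ynol (C15 epimers, 5'S): ring A–(7E,9E,11E,13E)-tetraene–C15H(OH)–C15'≡C14'–(12'E,10'E,8'E,6'E)-tetraene–ring B | CC1=C(/C=C/C(C)=C/C=C/C(C)=C/C(O)C#C/C(C)=C/C=C/C(C)=C/C=C2\[C@@H](C)CCCC2(C)C)C(C)(C)CCC1 | intermediate
15 | (5'S,6E,6'E)-14',15'-didehydro-4,5'-retro-β,β-carotene | CC1=CCCC(C)(C)\C1=C/C=C(C)/C=C/C=C(C)/C=C/C#C/C(C)=C/C=C/C(C)=C/C=C2\[C@@H](C)CCCC2(C)C | intermediate
16 | (5'S,6E,14'Z,6'E)-4,5'-retro-β,β-carotene | CC1=CCCC(C)(C)\C1=C/C=C(C)/C=C/C=C(C)/C=C/C=C\C(C)=C\C=C\C(C)=C\C=C2/[C@@H](C)CCCC2(C)C | intermediate
17 | (5'S,6E,6'E)-all-trans-4,5'-retro-β,β-carotene (CNP0257724.1) | CC1=CCCC(C)(C)\C1=C/C=C(C)/C=C/C=C(C)/C=C/C=C/C(C)=C/C=C/C(C)=C/C=C1\[C@@H](C)CCCC1(C)C | target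

## Step count and risks

Total steps: 14. Longest linear sequence: 14 steps (1 → 17); retinal 12 is a purchased partner that joins at step 11.

Steps most likely to fail:

1. Step 3. The enone may bind in the orientation that protonates C2 from the wrong face, giving low or inverted enantioselectivity, or the hindered substrate may turn over too slowly. Fallback: setting out from silyl enol ether 2, the Si–O bond is cleaved with MeLi in Et2O at 0 °C to give lithium 2,6,6-trimethylcyclohex-1-en-1-olate F1. This enolate is protonated at −78 °C with a stoichiometric chiral proton donor (a chiral imide derived from cis,cis-1,3,5-trimethylcyclohexane-1,3,5-tricarboxylic acid, the enantiomer that delivers S), followed by aqueous NH4Cl. Enantioselective protonation of this enolate is a well-studied reaction class. The route is rejoined at ketone 4.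

2. Step 12. After ionisation at C15, water may be captured at C14' and lead to Meyer–Schuster-type enone formation, the polyenyl cation may oligomerise, or the proton may be lost from the C13 methyl instead of C4. Fallback: setting out from ynol 14, the triple bond is first reduced by trans-hydroalumination with NaAlH2(OCH2CH2OMe)2 in THF at 0 °C, directed by the C15 alkoxide, to the (14'E)-dienyl carbinol F2. This far more easily ionised alcohol is dehydrated with pyridinium p-toluenesulfonate in toluene at 0 °C, with loss of the C4 proton, to give 17 directly; steps 13 and 14 are bypassed. This is second choice because the cation then reaches C6', so proton loss from C5' (giving β,β-carotene and erasing the stereocentre) can compete and the products would have to be separated by chromatography.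

3. Step 5. The 1,3-oxygen shift may be slow at the congested tertiary carbinol, dehydration toward the enyne and hydration (Rupe pathway) may intervene, the E/Z ratio at C6'=C7' may be unfavourable, or C5' may erode through γ-enolisation of the enal.

## Further compounds

F1 | step 3 | lithium 2,6,6-trimethylcyclohex-1-en-1-olate | [Li]OC1=C(C)CCCC1(C)C
F2 | step 12 | C40 dienyl carbinol (C15 epimers, 5'S, 14'E): ring A–(7E,9E,11E,13E)-tetraene–C15H(OH)–(14'E,12'E,10'E,8'E,6'E)-pentaene–ring B | CC1=C(/C=C/C(C)=C/C=C/C(C)=C/C(O)/C=C/C(C)=C/C=C/C(C)=C/C=C2\[C@@H](C)CCCC2(C)C)C(C)(C)CCC1
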